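If a catalyst simply turns over, its turnovers grow with the starting material present and with the minutes, and that bench rule is the one to count with here.

- summer: starting material 1 M; gas phase 71 mM (held); protic impurity 0.60 M; catalyst 100 mM; added ligand 77 mM; run made earlier
- flask: starting material 2.0 M; gas phase 71 mM (held); protic impurity 0.600 M; catalyst 100 mM; added ligand 77 mM; time 15 min

- summer (time / min: product / %, starting material / %): 0.833: 1.6, 66.8; 2.50: 4.1, 47.1; 4.00: 4.9, 40.3; 6.00: 7.2, 35.7; 10.0: 8.5, 31.8; 12.0: 9.3, 30.4

(readings scatter by 0.3 percentage points)

- at the start none of the gas phase is in solution

- Monday's: doubling the amount of catalyst, all else as stated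
- Wednesday's: doubling the saturation concentration of gas phase, all else as stated
- Friday's: doubling the transfer coefficient of the gas phase, all else as stated

- amount of product at 15 min, in percent of the starting material charged
- the change that raises the amount of product at 15 min, in percent of the starting material charged most ("none" if none brings more than 2 percentage points) (Monday's / Wednesday's / Friday's / none)
- amount of product at 15 min, in percent of the starting material charged, after Wednesday's

In the summer run, starting material lost but not found as product stands at 60.3% of charge, close to the ratio of protic impurity to starting material, 60.0%, so the reckoning lets protic impurity take its own amount of starting material. The summer catalyst reads 0.930 turnovers over a summed exposure of 302 M·s, which gives 0.00308 M⁻¹ s⁻¹, the turnover coefficient, turnovers per unit time per unit concentration of starting material.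

The rule stops where the ratio of added ligand to catalyst, 0.770, moves. The coefficient reads 0.00384 M⁻¹ s⁻¹ up to the first reading and 0.00177 M⁻¹ s⁻¹ late, about half, so catalyst charged is not catalyst working. The asked flask keeps that ratio. It holds a pool of 1.40 M and a count factor of 0.277, and taking the average starting material as the pool less half of the product, this reckoning gives 17.0%. Doubling the factor for Wednesday's, with the rate taken as proportional to gas, gives 30.4%. Monday's brings the ratio down to 0.385, so it is the pick here too. The early coefficient stands above the late one, with no gas lag to read, so Friday's promises little.

The forecast gives 15%, Monday's, and 24% after Wednesday's, below this reckoning: “Doubling gas saturation gives at most double, likely about 1.6×.”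

The flask gives 16.8%, with Monday's gaining 15 percentage points against 13 points for Wednesday's, which ends at 29.6%.

    starting material + protic impurity → quenched substrate (k = 0.0180 M⁻¹ s⁻¹)
    catalyst + added ligand ⇌ idle complex (K = 31.0 M⁻¹, k = 0.0240 M⁻¹ s⁻¹)
    gas phase ⇌ dissolved gas, rate k3*(csat - [dissolved gas]) (kL = 0.630 s⁻¹)
    starting material + dissolved gas + catalyst → catalyst + product (k = 0.0630 M⁻² s⁻¹)

In the flask, starting material has a half-life of 2.1 min against protic impurity at 0.352 min, and 47 min in the product step at 15.0 min. At 15.0 min the flask holds 30.0% quenched substrate and 53.2% starting material. Its coefficient reads 0.00302 M⁻¹ s⁻¹, taking the exposure from pool and end. A neighbour flask with 0.40 M of catalyst gives 51.8% product, 2.59 turnovers, and a coefficient of 0.00326 M⁻¹ s⁻¹.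

Readings and results come from a simulation from invented constants, noise included.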